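**Retrosynthetic overview**
1. The C3(ring A)–N1(ring B) bond is made last: the ring B indolide nitrogen attacks C3 of an S-activated ring A indol-2-yl methyl sulfoxide (extended Pummerer amination). The sulfoxide oxygen is the oxidant and the 2-SMe group is regenerated.
2. Ring A sulfoxide ⇐ 2-(methylthio)indole ⇐ 3-(methylthio)indole (acid 3→2 sulfenyl shift) ⇐ 3,4,5-tribromoaniline + MeSCH2CH(OMe)2 (Gassman indole synthesis).
3. Ring B nucleophile 2,4,6-tribromo-3-(methylthio)indole ⇐ C2 bromination of 4,6-dibromo-3-(methylthio)indole ⇐ 3,5-dibromoaniline + the same acetal (Gassman).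
4. Ring order: each pyrrole ring is closed on its preformed bromoarene; all six bromines and both sulfurs are in place before the union, and no ring is formed after it.

Assumption: the SMILES has no stereodescriptor and the molecule has no stereocentre; the hindered C3–N1 axis is unspecified, so the compound is made as drawn (any atropisomers as the racemate).

**Step 1**
Reactants: 1 3,4,5-tribromoaniline; 2 (methylthio)acetaldehyde dimethyl acetal
Product: 6 4,5,6-tribromo-3-(methylthio)-1H-indole, via N-chloro-3,4,5-tribromoaniline 3 (not isolated), via azasulfonium chloride 4 (not isolated), via rearranged aniline acetal 5 (not isolated)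
Conditions: t-BuOCl, CH2Cl2, −70 °C; 2; NaOMe, MeOH, −70 °C → rt; then 2 M aq HCl, Et2O, rt
Reagents that add atoms: none
Why: Gassman indole synthesis, in which deprotonation alpha to sulfur of the azasulfonium salt triggers a [2,3]-sigmatropic (Sommelet–Hauser) shift to the ortho carbon (both ortho positions of 1 are equivalent, so one regioisomer) and acid closes the pyrrole ring with loss of two MeOH; no stereocentre remains.

**Step 2**
Reactants: 6 4,5,6-tribromo-3-(methylthio)-1H-indole
Product: 7 4,5,6-tribromo-2-(methylthio)-1H-indole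
Conditions: CF3CO2H, ClCH2CH2Cl, 60 °C
Reagents that add atoms: none
Why: acid-catalysed 3→2 sulfenyl migration of 3-indolyl sulfides (sulfenyl transfer through the C3-protonated indoleninium), helped here by relief of the peri strain between 3-SMe and 4-Br.

**Step 3**
Reactants: 7 4,5,6-tribromo-2-(methylthio)-1H-indole
Product: 8 4,5,6-tribromo-2-(methylsulfinyl)-1H-indole (racemic at sulfur)
Conditions: mCPBA (1.0 equiv), CH2Cl2, −40 → −20 °C
Reagents that add atoms: 3-chloroperoxybenzoic acid (mCPBA), O=C(OO)c1cccc(Cl)c1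
Why: chemoselective sulfide-to-sulfoxide oxidation with one equivalent of peracid at low temperature, the electron-poor indole ring being inert; the sulfur stereocentre is racemic and is destroyed in step 6.

**Step 4**
Reactants: 9 3,5-dibromoaniline; 2 (methylthio)acetaldehyde dimethyl acetal
Product: 13 4,6-dibromo-3-(methylthio)-1H-indole, via N-chloro-3,5-dibromoaniline 10 (not isolated), via azasulfonium chloride 11 (not isolated), via rearranged aniline acetal 12 (not isolated)
Conditions: t-BuOCl, CH2Cl2, −70 °C; 2; NaOMe, MeOH, −70 °C → rt; then 2 M aq HCl, Et2O, rt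
Reagents that add atoms: none
Why: Gassman indole synthesis as in step 1; the symmetric aniline gives only the 4,6-dibromo isomer after the [2,3]-sigmatropic shift and acid ring closure.

**Step 5**
Reactants: 13 4,6-dibromo-3-(methylthio)-1H-indole
Product: 14 2,4,6-tribromo-3-(methylthio)-1H-indole
Conditions: NBS (1.05 equiv), dry CH2Cl2, 0 °C, dark
Reagents that add atoms: N-bromosuccinimide (NBS), O=C1CCC(=O)N1Br
Why: electrophilic bromination of a 3-substituted indole goes to C2, the only open pyrrole position, while the dibrominated benzo ring is deactivated.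

**Step 6**
Reactants: 8 4,5,6-tribromo-2-(methylsulfinyl)-1H-indole; 14 2,4,6-tribromo-3-(methylthio)-1H-indole
Product: 17 4,5,6-tribromo-2-(methylthio)-3-[2,4,6-tribromo-3-(methylthio)-1H-indol-1-yl]-1H-indole (target), via triflyloxysulfonium triflate 15 (not isolated), via sodium indolide 16 (not isolated)
Conditions: 8, Tf2O (1.05 equiv), 2,6-di-tert-butyl-4-methylpyridine (DTBMP, 3 equiv), CH2Cl2, −78 °C; then 16 (1.5 equiv, from 14, NaH, THF, 0 °C), −78 → −20 °C; aq NaHCO3
Reagents that add atoms: none
Why: Proposed new method: S-triflation of sulfoxide 8 turns the indole C2=C3 bond into a vinylsulfonium, so the indolide nitrogen of 16 (its only open nucleophilic site, C2 and C3 being blocked by Br and SMe) adds at C3 with expulsion of triflate from sulfur (additive, SN2′-type Pummerer pathway), and loss of the C3 proton to DTBMP restores the aromatic 2-(methylthio)indole, with the sulfoxide oxygen as internal oxidant and no stereocentre formed; the closest known reaction type is the extended (vinylogous) Pummerer oxidative cyclisation of indol-2-yl and imidazol-2-yl sulfoxides with tethered carbon or pyrrole-nitrogen nucleophiles, here proposed as an intermolecular C3–N coupling with a hindered indolide on a 3-unsubstituted 2-(methylsulfinyl)indole.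

**Compound list**
1 | 3,4,5-tribromoaniline | Nc1cc(Br)c(Br)c(Br)c1 | starting material
2 | (methylthio)acetaldehyde dimethyl acetal [1,1-dimethoxy-2-(methylthio)ethane] | CSCC(OC)OC | starting material
3 | N-chloro-3,4,5-tribromoaniline | ClNc1cc(Br)c(Br)c(Br)c1 | intermediate
4 | (2,2-dimethoxyethyl)(methyl)[(3,4,5-tribromophenyl)amino]sulfonium chloride | C[S+](CC(OC)OC)Nc1cc(Br)c(Br)c(Br)c1.[Cl-] | intermediate
5 | 3,4,5-tribromo-2-[2,2-dimethoxy-1-(methylthio)ethyl]aniline (racemic) | Nc1cc(Br)c(Br)c(Br)c1C(SC)C(OC)OC | intermediate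
6 | 4,5,6-tribromo-3-(methylthio)-1H-indole | CSc1c[nH]c2cc(Br)c(Br)c(Br)c12 | intermediate
7 | 4,5,6-tribromo-2-(methylthio)-1H-indole | CSc1cc2c(Br)c(Br)c(Br)cc2[nH]1 | intermediate
8 | 4,5,6-tribromo-2-(methylsulfinyl)-1H-indole (racemic at sulfur) | CS(=O)c1cc2c(Br)c(Br)c(Br)cc2[nH]1 | intermediate
9 | 3,5-dibromoaniline | Nc1cc(Br)cc(Br)c1 | starting material
10 | N-chloro-3,5-dibromoaniline | ClNc1cc(Br)cc(Br)c1 | intermediate
11 | [(3,5-dibromophenyl)amino](2,2-dimethoxyethyl)(methyl)sulfonium chloride | C[S+](CC(OC)OC)Nc1cc(Br)cc(Br)c1.[Cl-] | intermediate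
12 | 3,5-dibromo-2-[2,2-dimethoxy-1-(methylthio)ethyl]aniline (racemic) | Nc1cc(Br)cc(Br)c1C(SC)C(OC)OC | intermediate
13 | 4,6-dibromo-3-(methylthio)-1H-indole | CSc1c[nH]c2cc(Br)cc(Br)c12 | intermediate
14 | 2,4,6-tribromo-3-(methylthio)-1H-indole | CSc1c(Br)[nH]c2cc(Br)cc(Br)c12 | intermediate
15 | methyl(4,5,6-tribromo-1H-indol-2-yl)[(trifluoromethylsulfonyl)oxy]sulfonium trifluoromethanesulfonate | C[S+](OS(=O)(=O)C(F)(F)F)c1cc2c(Br)c(Br)c(Br)cc2[nH]1.[O-]S(=O)(=O)C(F)(F)F | intermediate
16 | sodium 2,4,6-tribromo-3-(methylthio)indol-1-ide | CSc1c(Br)[n-]c2cc(Br)cc(Br)c12.[Na+] | intermediate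
17 | 4,5,6-tribromo-2-(methylthio)-3-[2,4,6-tribromo-3-(methylthio)-1H-indol-1-yl]-1H-indole | CSc1[nH]c2cc(Br)c(Br)c(Br)c2c1-n1c(Br)c(SC)c2c(Br)cc(Br)cc21 | target

**Totals**
Total step count: 6. Longest linear sequence: 4 steps (1 → 6 → 7 → 8 → 17); the ring B branch is 2 steps (9 → 13 → 14) before the union.

**Three steps most likely to fail**

Step 6 (the proposed C3–N Pummerer amination). Risks:
- classical Pummerer reaction at the S-methyl group, giving an N–CH2–S linked product;
- attack of the indolide at sulfur;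
- simple proton transfer from the acidic N–H of 15 to 16;
- steric shielding of C3 by the 4-Br and of the nitrogen by the 2-Br.

Fallback (known chemistry), setting out from 7 with 13 as partner and coming back at 17:
- 7 is iodinated at C3 with N-iodosuccinimide (DMF, 0 °C) to 4,5,6-tribromo-3-iodo-2-(methylthio)-1H-indole F1.
- Boc2O and DMAP in MeCN give tert-butyl 4,5,6-tribromo-3-iodo-2-(methylthio)-1H-indole-1-carboxylate F2.
- Ullmann–Goldberg N-arylation of 13 with F2 (CuI 10 mol %, trans-N,N′-dimethylcyclohexane-1,2-diamine, K3PO4, toluene, 80 °C; the C–I bond reacts ahead of the C–Br bonds) gives tert-butyl 4,5,6-tribromo-3-[4,6-dibromo-3-(methylthio)-1H-indol-1-yl]-2-(methylthio)-1H-indole-1-carboxylate F3.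
- NBS (CH2Cl2, 0 °C) brominates C2 of ring B, ring A being deactivated by Boc, to give tert-butyl 4,5,6-tribromo-2-(methylthio)-3-[2,4,6-tribromo-3-(methylthio)-1H-indol-1-yl]-1H-indole-1-carboxylate F4.
- CF3CO2H in CH2Cl2 removes the Boc group to give 17.

Step 2 (3→2 sulfenyl shift). The tribrominated indole is hard to protonate at C3 and is a weak C2 nucleophile, so the intermolecular sulfenyl shuttle may stall. Fallback, setting out from 6 and coming back at 7:
- 6 is sulfenylated at C2 with the strong electrophile dimethyl(methylthio)sulfonium tetrafluoroborate (CH2Cl2, 0 °C → rt) to give 4,5,6-tribromo-2,3-bis(methylthio)-1H-indole F5.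
- The 3-sulfide is then removed selectively with 2-sulfanylbenzoic acid in CF3CO2H at rt (C3 protonation is now assisted by the 2-SMe donor, and the thiol takes up the MeS group), giving 7.

Step 5 (C2 bromination with NBS beside a sulfide). Risks are oxidation or bromosulfonium chemistry at sulfur and over-bromination at C7. Fallback, setting out from 9 and coming back at 14, which avoids electrophilic bromination altogether:
- 9 is N-chlorinated to 10 (t-BuOCl, CH2Cl2, −70 °C) and treated with methyl (methylthio)acetate to give [(3,5-dibromophenyl)amino](2-methoxy-2-oxoethyl)(methyl)sulfonium chloride F6.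
- NaOMe in MeOH induces the [2,3]-shift to methyl 2-(2-amino-4,6-dibromophenyl)-2-(methylthio)acetate F7.
- Aq HCl lactamises F7 to racemic 4,6-dibromo-3-(methylthio)indolin-2-one F8 (Gassman oxindole synthesis).
- POBr3 with imidazole in ClCH2CH2Cl at 80 °C converts the lactam into the 2-bromoindole 14.

**Further compounds**
F1 | step 6 | 4,5,6-tribromo-3-iodo-2-(methylthio)-1H-indole | CSc1[nH]c2cc(Br)c(Br)c(Br)c2c1I
F2 | step 6 | tert-butyl 4,5,6-tribromo-3-iodo-2-(methylthio)-1H-indole-1-carboxylate | CSc1c(I)c2c(Br)c(Br)c(Br)cc2n1C(=O)OC(C)(C)C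
F3 | step 6 | tert-butyl 4,5,6-tribromo-3-[4,6-dibromo-3-(methylthio)-1H-indol-1-yl]-2-(methylthio)-1H-indole-1-carboxylate | CSc1c(-n2cc(SC)c3c(Br)cc(Br)cc32)c2c(Br)c(Br)c(Br)cc2n1C(=O)OC(C)(C)C
F4 | step 6 | tert-butyl 4,5,6-tribromo-2-(methylthio)-3-[2,4,6-tribromo-3-(methylthio)-1H-indol-1-yl]-1H-indole-1-carboxylate | CSc1c(-n2c(Br)c(SC)c3c(Br)cc(Br)cc32)c2c(Br)c(Br)c(Br)cc2n1C(=O)OC(C)(C)C
F5 | step 2 | 4,5,6-tribromo-2,3-bis(methylthio)-1H-indole | CSc1[nH]c2cc(Br)c(Br)c(Br)c2c1SC
F6 | step 5 | [(3,5-dibromophenyl)amino](2-methoxy-2-oxoethyl)(methyl)sulfonium chloride | COC(=O)C[S+](C)Nc1cc(Br)cc(Br)c1.[Cl-]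
F7 | step 5 | methyl 2-(2-amino-4,6-dibromophenyl)-2-(methylthio)acetate (racemic) | COC(=O)C(SC)c1c(N)cc(Br)cc1Br
F8 | step 5 | 4,6-dibromo-3-(methylthio)indolin-2-one (racemic) | CSC1C(=O)Nc2cc(Br)cc(Br)c21
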